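The numbers in the tables stem from a simulated flask with constants of no real substance; noise was put on by code.

| setting | Saturday's | Sunday's | flask |
|---|---|---|---|
| left-handed substrate | 0.050 M | 0.075 M | 0.050 M |
| right-handed substrate | 0.050 M | 0.075 M | 0.050 M |
| reagent | 2 equiv (fed, over 80 min) | 2 equiv (fed, over 80 min) | 2.00 equiv (fed, over 80 min) |
| free catalyst | 0.24 mol% | 0.24 mol% | 0.24 mol% |
| remark | the very flask that is asked about, followed so far; the fed solution adds 0.20 times the starting volume | run made earlier; the fed solution adds 0.20 times the starting volume | the fed solution adds 0.20 times the starting volume |
| time |  |  | 5.0 h |

Saturday's run (percent of the left-handed substrate and right-handed substrate together charged)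

| time / h | left-handed product / % | right-handed product / % |
|---|---|---|
| 0.200 | 0.8 | 0 |
| 0.333 | 1.0 | 0 |
| 0.500 | 1.3 | 0 |
| 0.833 | 4.0 | 0.7 |
| 1.50 | 6.0 | 1.8 |
| 2.50 | 11.7 | 5.2 |

Sunday's run (percent of the left-handed substrate and right-handed substrate together charged)

| time / min | left-handed product / % | right-handed product / % |
|---|---|---|
| 8.00 | 1.5 | 0.2 |
| 25.0 | 2.3 | 0 |
| 40.0 | 5.8 | 0.7 |
| 60.0 | 8.5 | 0.9 |
| 90.0 | 15.4 | 3.6 |
| 120 | 20.5 | 4.7 |

(scatter of a reading: 1 percentage point)

1. excess of left-handed product over right-handed product in the product at 6.0 min
2. excess of left-handed product over right-handed product in the product at 5.0 h
3. part of the left-handed substrate and right-handed substrate charged together that has reacted at 5.0 h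

- free catalyst is single-handed; left-handed substrate and right-handed substrate are mirror images of each other, charged as a racemate, each of them at the stated concentration
- charges are per starting volume, the dose included; the dosed solution carries all of it
- an excess is below zero if the other one leads

Early in Saturday's run, which is the flask asked about, the left-handed product stands by itself: 1.3% against 0% of right-handed product at 0.500 h.

Where does the right-handed product come from? I read it as left-handed product turning over, a racemisation. So I reckon the small thing, the gap between the two products, and treat the large total as a mere supply.

How fast is the leak? In the last hour of Saturday's run the right-handed product gains 3.4 percentage points, which over the mean gap is 0.636 /h. Sunday's last hour gives 0.325 /h. Each reading scatters by 1 point, so I take the mean of these two.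

What does the gap do with it? Each turning takes one from the left and gives one to the right, so the gap falls at 2 times the leak. The inverse of that falling rate, 1.04 h, is the gap's memory: once a run has outlasted it at a steady pace of making left-handed product, the gap stands near the product made during the last memory. At 6.0 min, far shorter than that, the excess should still be high.

And at 5.0 h? Saturday's total gains 12 points between 0.833 h and 2.50 h. Held at that pace, the total reaches 35.2% and the gap 7.6 points, so I reckon an excess of 21.6%.

The weak spot? Saturday's readings stop at 2.50 h, and that pace is merely assumed beyond them.

The forecast stands at 90%, 32% and 31%, in the order asked, with the right-handed product taken as “an unselective background reaction”; on the last two it differs from my reckoning.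

The flask gives 92.6%, 13.8% and 26.6%, in the same order.

    reagent + free catalyst + left-handed substrate → free catalyst + left-handed product (k = 34000 /M²/h)
    2 reagent → homo dimer (k = 0.110 /M/h)
    reagent + free catalyst + right-handed substrate → free catalyst + right-handed product (k = 770 /M²/h)
    left-handed product ⇌ right-handed product (k = 0.480 /h)
    free catalyst → spent catalyst (k = 0.200 /h)
    left-handed substrate ⇌ right-handed substrate (k = 2.00 /h)

The forecast parts from the flask on the late excess, standing 18 points above it. From 2.50 h to 5.0 h the total in this flask gains 10 points, so one memory at that mean pace holds 4.1 points, an excess of 15.6% against the flask's 13.8%. For the neighbour charged with 0.96 mol% of free catalyst, I scale that pace by the ratio of the first step's rates at 5.0 h, taken from the catalyst charges and the amounts of left-handed substrate and reagent then: 1.29. Over its 58.2% reacted, the same reckoning gives 9.22%, and that neighbour gives 9.93%.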